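The earlier runs and the new flask are simulated on assumed constants; the scatter is artificial.

The target is made on the catalyst, so the decision for the next run is how much free catalyst to charge, with the other charges left as they stand.

| setting | maple | birch | oak | flask |
|---|---|---|---|---|
| starting material | 0.062 M | 0.062 M | 0.062 M | 0.062 M |
| second substrate | 0.031 M | 0.046 M | 0.062 M | 0.0620 M |
| partner | 0.0682 M | 0.0682 M | 0.10 M | 0.0682 M |
| free catalyst | 0.43 mM | 0.43 mM | 0.43 mM | 0.43 mM |
| impurity | 0.19 mM | 0.19 mM | 0.19 mM | 0.19 mM |
| remark | run made earlier | run made earlier | run made earlier |  |

- maple (time / h: target / %, starting material / %): 5.00: 4.1, 51.6; 12.0: 7.7, 25.1; 25.0: 11.3, 13.7; 40.0: 15.4, 11.4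
- birch (time / h: target / %, starting material / %): 10.0: 6.1, 30.4; 20.0: 9.1, 16.0; 25.0: 10.4, 14.0; 40.0: 12.9, 12.5
- oak (time / h: target / %, starting material / %): 5.00: 4.3, 51.2; 12.0: 7.8, 24.9; 25.0: 12.0, 13.5; 40.0: 15.1, 11.3

(standard deviation of a reading: 0.3 percentage points)

- the numbers in the tables scatter with a standard deviation of 0.3 percentage points
- on the list of suspects stand: starting material + free catalyst <-> catalyst intermediate A; free catalyst + impurity -> spent catalyst; starting material <-> dormant form; partner + catalyst intermediate B -> free catalyst + second product; partner + catalyst intermediate A -> free catalyst + target; second substrate + free catalyst <-> catalyst intermediate B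
- what has gone from starting material into another species counts as reacted, even if it can come back
- no earlier run changes the charge of free catalyst; that part of a forecast is a guess

1. factor on the rate of making target when 10 % of the starting material are converted if free catalyst is charged twice over
2. factor on the rate when 10 % of the starting material are converted if free catalyst is charged at 4.0 mM instead

Maple shows 4.1 % target at 5.00 h with 51.6 % starting material remaining, which is further along than the 10 % conversion asked about. So at that moment I freeze starting material, second substrate and partner near their charges, and what changes with the catalyst charge is how much catalyst works.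

Impurity is charged at 0.19 mM, less than the 0.43 mM of free catalyst, so impurity is the limiting reagent of their reaction. I assume that each impurity removes one catalyst before the moment I look. This is a guess, because the three runs share one catalyst charge.

My quantity is live catalyst, the charge of free catalyst minus the charge of impurity, here 0.240 mM. Taking the rate as proportional to live catalyst, I reckon a factor of 2.79 for the doubled charge and 15.9 at 4.0 mM. The second factor is larger than the 9.30 rise in the charge, so I would charge 4.0 mM.

The forecast gives 2.5 (range 2 to 2.9) and 12.5 (range 8.5 to 16.5), which differ from my values. Its words are: “The runs cannot resolve this, so I take values in between.”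

The simulation gives 2.76 and 15.2, so the forecast's second value is low by a factor of 1.22.

    starting material + free catalyst ⇌ catalyst intermediate A (K = 82.0 M⁻¹, k = 410 M⁻¹ h⁻¹)
    free catalyst + impurity → spent catalyst (k = 3.20 × 10⁵ M⁻¹ h⁻¹)
    starting material ⇌ dormant form (K = 5.60, k = 0.130 h⁻¹)
    partner + catalyst intermediate B → free catalyst + second product (k = 120 M⁻¹ h⁻¹)
    partner + catalyst intermediate A → free catalyst + target (k = 68.0 M⁻¹ h⁻¹)
    second substrate + free catalyst ⇌ catalyst intermediate B (K = 46.0 M⁻¹, k = 1300 M⁻¹ h⁻¹)

In this flask the impurity as charged takes a free catalyst at 60.8 h⁻¹, which is a time of 0.0164 h, far shorter than the 0.757 h at which the rate is read. At 3.00 h this flask holds impurity at 0 % of its charge and spent catalyst at 44.2 % of the catalyst charged, while a flask charged at 4.0 mM, with 3.81 mM live catalyst, holds spent catalyst at 4.75 % of its catalyst at 10 % conversion.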